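**Plan**

Locants: the ring A half keeps N-methylflindersine numbering (O1, C2, C3, C4, C4a, C5=O, N6, C10b); the second quinolone is primed (C2'=O, C3', C4'–O4') and its side chain is C1'', C2'', C3''.
Retrosynthesis: water is removed from the side chain (C3''–OH to C2''=C3''), then the central dihydropyran is cut by a retro-[4+2] at C3–C1'' and C4–O4'. This gives two molecules of N-methylflindersine, whose pyran is cut at C4–C4a and O1–C2 to 4-hydroxy-1-methylquinolin-2(1H)-one and prenal.
Enabling feature: the 2H-pyran of N-methylflindersine is a tertiary allylic vinylogous ester (O1–C2) that can open to the heterodiene O4'=C4'–C3'=C1'' of a 3-alkylidenequinoline-2,4-dione, while its C3=C4 bond is the nucleophilic end of the dienol ether O1–C10b=C4a–C4=C3. One compound therefore supplies both partners, as in the presumed biosynthesis.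
Forward order: pyran ring A (step 1), central dihydropyran by enantioselective dimerisation (step 2), Markovnikov hydration of the side-chain alkene (step 3).
Stereochemistry: C3, C4 and C1'' all arise in step 2. The cis ring fusion follows from suprafacial addition to the ring alkene, the anti C1''/C3 relation from an exo approach, and the absolute configuration from the chiral Brønsted acid counter-anion.

Key step: step 2

Remark: the sense of induction of a chiral counter-anion in a new ion-pair reaction cannot be predicted with certainty; whichever antipode of the acid delivers the drawn series in the first experiments is to be used.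

**Route**

Step 1
Reactants: 1 4-hydroxy-1-methylquinolin-2(1H)-one; 2 3-methylbut-2-enal
Product: 4 N-methylflindersine (2,2,6-trimethyl-2H-pyrano[3,2-c]quinolin-5(6H)-one), via ring-opened dienone 3 (not isolated)
Conditions: ethylenediammonium diacetate (10 mol %), DMF, 100 °C
Reagents that add atoms: none
Why: Knoevenagel condensation of the vinylogous acid 1 with the enal gives dienone 3, which closes through the C4 carbonyl oxygen by oxa-6π electrocyclisation to the angular 2H-pyran; no stereocentre is formed.

Step 2
Reactants: 4 N-methylflindersine (two molecules; one is opened by the acid to the heterodiene, the other serves as the 2π partner)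
Product: 6 (3R,4S,1''R)-configured cis-fused dimer of N-methylflindersine bearing a 2-methylprop-1-enyl group at C1'', via vinyl-outside dienone isomer 5 (not isolated)
Conditions: N-triflylphosphoramide of 3,3'-bis(2,4,6-triisopropylphenyl)-BINOL (10 mol %) as the single enantiomer that leads to the (3R,4S,1''R) series, toluene (1 M), 5 Å MS, 40 °C
Reagents that add atoms: none
Why: Proposed new method: the chiral acid protonates the C5 carbonyl of one molecule of 4 and so turns O1 into a vinylogous carboxylic acid leaving group; the tertiary allylic O1–C2 bond then ionises reversibly (at 40 °C the purely thermal retro-oxa-6π opening is too slow to contribute) to a hydroxyquinolinone carrying a dimethylallyl cation at C3', held as a contact ion pair with the chiral anion, and because this cation is the conjugate acid of the 3-alkylidenequinoline-2,4-dione and its C3'–C1'' bond has largely single-bond character, it equilibrates with the rotamer that has the dimethylvinyl group syn to C2', which is protonated 5; C3 of a second molecule of 4 then attacks C1'' and the C4 vinylogous oxocarbenium ion so formed is captured by O4' in the same ion pair. The closest known reaction types are the chiral phosphoric acid and N-triflylphosphoramide catalysed inverse-electron-demand oxa-Diels–Alder reactions of in situ generated ortho-quinone methides with styrenes and enol ethers, the domino Knoevenagel/hetero-Diels–Alder reaction of 4-hydroxyquinolin-2-ones, and the thermal retro-oxa-6π/hetero-Diels–Alder isomerisation of 2H-chromenes to citrans; new are the intermolecular use of an acid-opened 2H-pyran as heterodiene and the asymmetric catalysis. The central dihydropyran closes as a highly asynchronous [4+2] cycloaddition (O4'=C4'–C3'=C1'' plus C3=C4), whose second bond is, in the stepwise limit, a 6-exo-trig capture of the C4 cation by O4'. C3 and C4 should become cis because both new bonds are delivered to the same face of the ring (Z)-alkene, C1'' should carry its side chain anti to C2 (H-1'' trans to H-3) through an exo approach in which the pyran ring of 4 and its pseudo-axial C2 methyl group point away from the quinolinedione plane, and the absolute sense is set by the chiral anion shielding one face of the hydrogen-bonded heterodiene. The step needs chemoselectivity for O1–C2 ionisation over protonation of C3=C4 (which would lead to head-to-tail chromene-type dimers), sought through a confined acid of moderate strength and the low basicity of the electron-poor C3=C4 bond; it also needs attack at C1'' instead of the tertiary C3'' terminus (steric hindrance at C3'') and closure through O4' instead of O2' (it gives the more stable 4-alkoxyquinolin-2-one).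

Step 3
Reactants: 6 (3R,4S,1''R)-configured cis-fused dimer bearing a 2-methylprop-1-enyl group at C1''
Product: 7 target (3R,4S,1''R)-hexacycle bearing a 2-hydroxy-2-methylpropyl group at C1''
Conditions: Co(acac)2 (20 mol %), PhSiH3, O2 (1 atm), THF, rt
Reagents that add atoms: dioxygen, O=O
Why: Mukaiyama hydration: hydrogen-atom transfer from a cobalt hydride to C2'' of the trisubstituted alkene gives the tertiary C3'' radical, which is trapped by O2 and reduced to the tertiary alcohol with Markovnikov regiochemistry; no stereocentre is created and C3, C4 and C1'' are not touched.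

**Compound list**

1 | 4-hydroxy-1-methylquinolin-2(1H)-one | Cn1c(=O)cc(O)c2ccccc21 | starting material
2 | 3-methylbut-2-enal (prenal) | CC(C)=CC=O | starting material
3 | (3E)-1-methyl-3-(3-methylbut-2-en-1-ylidene)quinoline-2,4(1H,3H)-dione (Knoevenagel product of step 1; dimethylvinyl group syn to the C4 ketone) | CN1C(=O)/C(=C/C=C(C)C)C(=O)c2ccccc21 | intermediate
4 | N-methylflindersine, 2,2,6-trimethyl-2H-pyrano[3,2-c]quinolin-5(6H)-one | Cn1c(=O)c2c(c3ccccc31)OC(C)(C)C=C2 | intermediate
5 | (3Z)-1-methyl-3-(3-methylbut-2-en-1-ylidene)quinoline-2,4(1H,3H)-dione (dimethylvinyl group syn to the C2 amide carbonyl; formed and engaged in step 2 as its conjugate acid in the ion pair with the catalyst anion, neutral form shown) | CN1C(=O)/C(=C\C=C(C)C)C(=O)c2ccccc21 | intermediate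
6 | (3R,4S,1''R)-dimer: C3 of one N-methylflindersine unit bonded to C1'' and C4 bonded to O4' of a 4-oxy-1-methylquinolin-2-one unit, cis-fused (H-3/H-4 cis, H-1''/H-3 trans), 2-methylprop-1-enyl at C1'' | Cn1c(=O)c2c(c3ccccc31)OC(C)(C)[C@H]1[C@@H]2Oc2c(c(=O)n(C)c3ccccc23)[C@@H]1C=C(C)C | intermediate
7 | target: the same (3R,4S,1''R)-hexacycle with a 2-hydroxy-2-methylpropyl group at C1'' | Cn1c(=O)c2c(c3ccccc31)OC(C)(C)[C@H]1[C@@H]2Oc2c(c(=O)n(C)c3ccccc23)[C@@H]1CC(C)(C)O | target

**Step count and risks**

Total step count: 3. Longest linear sequence: 3.

Steps most likely to fail: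

1. Step 2 (proposed new method). The ion pair may re-close to 4 faster than it is intercepted. Protonation of C3=C4 may divert material into head-to-tail dimerisation, and loss of a proton from a C3'' methyl group may lead to the 1,3-diene and its Diels–Alder dimers. Facial discrimination by the anion may be poor, at C1'' or in the absolute sense. The fallback uses known chemistry, sets out from 4 and returns at 7, so that step 3 is not needed. Jacobsen–Katsuki epoxidation of 4 with (S,S)-N,N'-bis(3,5-di-tert-butylsalicylidene)-1,2-cyclohexanediaminomanganese chloride (a trivalent manganese complex), NaOCl and 4-phenylpyridine N-oxide in CH2Cl2 at 0 °C should give (3S,4S)-3,4-epoxy-N-methylflindersine F1, by analogy with 2,2-dimethylchromenes; this fixes the absolute configuration. Separately, Reimer–Tiemann formylation of 1 (CHCl3, aq. NaOH) gives 4-hydroxy-1-methyl-2-oxo-1,2-dihydroquinoline-3-carbaldehyde F2, and Wittig olefination (Ph3P=CHCO2Me, toluene, 80 °C) gives the (E)-acrylate F3. Opening of the epoxide at the activated C4 by the 4-oxygen of the acrylate (Cs2CO3, DMF, 50 °C) with inversion should give the trans-(3S,4R)-hydroxy ether F4. Acylation with PhOC(S)Cl and DMAP in MeCN gives the O-phenyl thionocarbonate F5. Barton–McCombie-type radical generation ((TMS)3SiH, AIBN, toluene, 90 °C, slow addition) gives the planar C3 radical, which closes the central ring by 6-exo-trig addition to the acrylate β-carbon C1'' on the C4–O4' tether (a Ueno–Stork-type cyclisation). The C4 stereocentre directs cis fusion and the ester arm is expected anti to C2, to give the (3R,4S,1''R)-methyl ester F6. MeMgBr with CeCl3 in THF at −78 to 0 °C then converts the ester into the tertiary alcohol 7.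

2. Step 3. The tertiary radical may be reduced to the alkane instead of being oxygenated, or hydrogen abstraction may occur at the doubly activated C4–H. The fallback sets out from 6 and returns at 7 by an ionic two-stage hydration. Oxymercuration (Hg(OAc)2, a divalent mercury salt, THF/H2O, rt) places mercury on C2'' and hydroxyl on C3'' to give the β-hydroxyalkylmercury acetate F7. Reductive demercuration (NaBH4, aq. NaOH) then gives 7.

3. Step 1. A second molecule of 1 may add to dienone 3 in a Michael reaction (bis-adduct), or closure may occur through the amide oxygen to give the linear pyrano[2,3-b]quinolinone isomer. The fallback sets out from 1 and returns at 4 and fixes the regiochemistry through an O4 ether. Alkylation of 1 with 3-chloro-3-methylbut-1-yne (DBU, CuCl2 cat., MeCN, 0 °C) gives 1-methyl-4-[(2-methylbut-3-yn-2-yl)oxy]quinolin-2(1H)-one F8. Heating in N,N-diethylaniline at 180 °C (propargyl Claisen rearrangement, 1,5-hydrogen shift, oxa-6π closure) gives 4.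

**Further compounds**

F1 | step 2 | (3S,4S)-3,4-epoxy-2,2,6-trimethyl-3,4-dihydro-2H-pyrano[3,2-c]quinolin-5(6H)-one | Cn1c(=O)c2c(c3ccccc31)OC(C)(C)[C@H]1O[C@@H]21
F2 | step 2 | 4-hydroxy-1-methyl-2-oxo-1,2-dihydroquinoline-3-carbaldehyde | Cn1c(=O)c(C=O)c(O)c2ccccc21
F3 | step 2 | methyl (E)-3-(4-hydroxy-1-methyl-2-oxo-1,2-dihydroquinolin-3-yl)acrylate | COC(=O)/C=C/c1c(O)c2ccccc2n(C)c1=O
F4 | step 2 | methyl (E)-3-{4-[((3S,4R)-3-hydroxy-2,2,6-trimethyl-5-oxo-3,4,5,6-tetrahydro-2H-pyrano[3,2-c]quinolin-4-yl)oxy]-1-methyl-2-oxo-1,2-dihydroquinolin-3-yl}acrylate | Cn1c(=O)c2c(c3ccccc31)OC(C)(C)[C@@H](O)[C@@H]2Oc2c(/C=C/C(=O)OC)c(=O)n(C)c3ccccc23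
F5 | step 2 | O-phenyl thionocarbonate of the C3 hydroxyl of F4, (3S,4R) | Cn1c(=O)c2c(c3ccccc31)OC(C)(C)[C@@H](OC(=S)Oc3ccccc3)[C@@H]2Oc2c(/C=C/C(=O)OC)c(=O)n(C)c3ccccc23
F6 | step 2 | (3R,4S,1''R)-hexacycle bearing a 2-methoxy-2-oxoethyl group at C1'' | Cn1c(=O)c2c(c3ccccc31)OC(C)(C)[C@H]1[C@@H]2Oc2c(c(=O)n(C)c3ccccc23)[C@@H]1CC(=O)OC
F7 | step 3 | (3R,4S,1''R)-hexacycle bearing a 1-(acetoxymercurio)-2-hydroxy-2-methylpropyl group at C1'' (both C2'' epimers) | Cn1c(=O)c2c(c3ccccc31)OC(C)(C)[C@H]1[C@@H]2Oc2c(c(=O)n(C)c3ccccc23)[C@@H]1C([Hg]OC(C)=O)C(C)(C)O
F8 | step 1 | 1-methyl-4-[(2-methylbut-3-yn-2-yl)oxy]quinolin-2(1H)-one | Cn1c(=O)cc(OC(C)(C)C#C)c2ccccc21
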